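**Retrosynthetic overview**

1. Feature: in the eight-membered carbocycle, dihydrobenzofuran C3 and indane C2 are bonded to the neighbouring carbons C3a and C4 of the benzofuran benzo ring (ring D). This ortho acyl/alkyl pair is what an aryne leaves when it inserts into the C(=O)–C(alpha) bond of a beta-keto ester.
2. Target ⇒ octamethyl ether 34 ⇒ pentacyclic ketone 26 (dihydrofuran by [4+1] annulation of an ortho-quinone methide at benzofuran C3 with a 4-methoxybenzyl sulfur ylide) ⇒ keto ester 21 (indane by Friedel–Crafts closure of an anisyl carbinol onto ring B).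
3. Key disconnection: 21 ⇒ tetralone beta-keto ester 11 + 3,5-dimethoxybenzyne from silyl triflate 19; the tetralone already holds the bridge methine, its bond to ring C and the future indane C3.
4. 11 ⇒ trans-3,4-diaryltetralone 10 (Claisen ethoxycarbonylation) ⇒ hydroxy ketone 9 (Friedel–Crafts) ⇒ lactone 7 + aryllithium; the absolute configuration comes from a dynamic kinetic transfer hydrogenation of keto ester 5.
5. Ring order: six-membered tetralone ring on ring C, then the eight-membered ring with ring D (key step), then the indane five-membered ring, then the dihydrofuran ring.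

Key step: step 10

Labels: benzofuran and indane numbering of the target; ring B = indane benzo ring; ring C = resorcinol ring bonded to the bridge methine (the CH bearing a 4-hydroxyphenyl group) and to benzofuran C3; ring D = benzofuran benzo ring.

Assumption: carbinol and sulfone carbons that are ionised in a later step (in 6, 7, 9, 22, 25, 28, 29) need no stereocontrol; in step 3 the faster-reacting ketone epimer is taken to be the Felkin–Anh-matched one, and if the other epimer reacted faster the (R,R)-catalyst would deliver the same 3S centre.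

**Route**

Step 1
Reactants: 1 4'-methoxyacetophenone; 2 1-bromo-3,5-dimethoxybenzene
Product: 3 2-(3,5-dimethoxyphenyl)-1-(4-methoxyphenyl)ethan-1-one
Conditions: Pd2(dba)3 (1.5 mol%), Xantphos, NaOtBu, THF, 70 °C
Reagents that add atoms: none
Why: Palladium-catalysed ketone alpha-arylation (Buchwald–Hartwig type) should couple the methyl ketone enolate once with the aryl bromide, because the product is held as its more hindered sodium enolate; no stereocentre is formed.

Step 2
Reactants: 3 2-(3,5-dimethoxyphenyl)-1-(4-methoxyphenyl)ethan-1-one; 4 ethyl bromoacetate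
Product: 5 ethyl 3-(3,5-dimethoxyphenyl)-4-(4-methoxyphenyl)-4-oxobutanoate (racemic)
Conditions: LiN(SiMe3)2, THF, −78 °C; then 4, −78 → 0 °C
Reagents that add atoms: none
Why: Enolate C-alkylation (SN2) of the benzylic ketone alpha-carbon with a reactive alpha-halo ester; the new centre is racemic and is deliberately left as a configurationally labile alpha-aryl ketone centre.

Step 3
Reactants: 5 ethyl 3-(3,5-dimethoxyphenyl)-4-(4-methoxyphenyl)-4-oxobutanoate
Product: 7 (4S,5S)-4-(3,5-dimethoxyphenyl)-5-(4-methoxyphenyl)dihydrofuran-2(3H)-one (cis lactone), via hydroxy ester 6 (not isolated)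
Conditions: RuCl[(S,S)-TsDPEN](p-cymene) (2 mol%), HCO2H/Et3N (5:2), DMF, 40 °C; then p-TsOH·H2O (cat.), toluene, 60 °C
Reagents that add atoms: none
Why: Noyori-type asymmetric transfer hydrogenation with dynamic kinetic resolution, in which the alpha-aryl ketone epimerises through its enol in the amine-buffered medium, the (S,S)-catalyst delivers hydride to the aryl ketone face that gives the S carbinol, and the 3S epimer, whose Felkin–Anh face matches that delivery, should be reduced faster, so that the future indane C3 centre is fixed before acid closes the cis lactone with loss of ethanol.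

Step 4
Reactants: 7 (4S,5S)-4-(3,5-dimethoxyphenyl)-5-(4-methoxyphenyl)dihydrofuran-2(3H)-one; 2 1-bromo-3,5-dimethoxybenzene
Product: 9 (3S,4S)-1,3-bis(3,5-dimethoxyphenyl)-4-hydroxy-4-(4-methoxyphenyl)butan-1-one (in equilibrium with its cyclic hemiketal), via 3,5-dimethoxyphenyllithium 8 (not isolated)
Conditions: 2, n-BuLi, THF, −78 °C; then 7, −78 °C; AcOH quench at −78 °C
Reagents that add atoms: none
Why: Bromine–lithium exchange followed by single addition of the aryllithium to the lactone carbonyl, where the lithium hemiketal alkoxide persists at −78 °C and so should prevent a second addition; both stereocentres are untouched.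

Step 5
Reactants: 9 (3S,4S)-1,3-bis(3,5-dimethoxyphenyl)-4-hydroxy-4-(4-methoxyphenyl)butan-1-one
Product: 10 (3R,4R)-3-(3,5-dimethoxyphenyl)-5,7-dimethoxy-4-(4-methoxyphenyl)-3,4-dihydronaphthalen-1(2H)-one (3,4-trans)
Conditions: TfOH (10 mol%), HFIP, 0 °C
Reagents that add atoms: none
Why: Intramolecular Friedel–Crafts alkylation, in which the 4-methoxybenzylic cation is captured in a six-membered closure by the carbon of the 3,5-dimethoxybenzoyl ring that is ortho to the carbonyl and ortho/para to the two methoxy groups, and the new C4 centre should form trans to the C3 aryl group because both aryl groups sit pseudo-equatorial in the chair-like closure (the change of the C3 descriptor from S to R is a priority effect only).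

Step 6
Reactants: 10 (3R,4R)-3-(3,5-dimethoxyphenyl)-5,7-dimethoxy-4-(4-methoxyphenyl)-3,4-dihydronaphthalen-1(2H)-one
Product: 11 ethyl (2R,3S,4R)-3-(3,5-dimethoxyphenyl)-5,7-dimethoxy-4-(4-methoxyphenyl)-1-oxo-1,2,3,4-tetrahydronaphthalene-2-carboxylate (2,3-trans, 3,4-trans; keto/enol mixture)
Conditions: NaH, (EtO)2CO, THF, 66 °C; AcOH quench
Reagents that add atoms: diethyl carbonate, CCOC(=O)OCC
Why: Crossed Claisen condensation at the only enolisable position, driven by formation of the beta-keto ester enolate; the epimerisable C2 centre should settle trans to the C3 aryl group.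

Step 7
Reactants: 12 3,5-dimethoxyphenol
Product: 13 3,5-dimethoxyphenyl isopropylcarbamate
Conditions: i-PrNCO, Et3N (cat.), CH2Cl2, 23 °C
Reagents that add atoms: isopropyl isocyanate, CC(C)N=C=O
Why: Base-catalysed addition of the phenol to the isocyanate (carbamoylation) installs an ortho-directing group that can be removed later under mild conditions.

Step 8
Reactants: 13 3,5-dimethoxyphenyl isopropylcarbamate
Product: 17 3,5-dimethoxy-2-(trimethylsilyl)phenyl isopropylcarbamate, via N-silyl carbamate 14 (not isolated), via ortho-lithiated carbamate 15 (not isolated), via bis-silyl carbamate 16 (not isolated)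
Conditions: TBSOTf, TMEDA, Et2O, 0 °C; n-BuLi, TMEDA, −78 °C; TMSCl, −78 → 23 °C; aq. NaHSO4
Reagents that add atoms: chlorotrimethylsilane, C[Si](C)(C)Cl
Why: Carbamate-directed ortho-metalation after transient N-silylation, then silyl quench; the carbamate is the stronger director, the position between it and a methoxy group is lithiated, and the two such positions are equivalent by symmetry, so one regioisomer should result.

Step 9
Reactants: 17 3,5-dimethoxy-2-(trimethylsilyl)phenyl isopropylcarbamate
Product: 19 3,5-dimethoxy-2-(trimethylsilyl)phenyl trifluoromethanesulfonate, via silyl phenol 18 (not isolated)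
Conditions: DBU, Et2NH, MeCN, 40 °C; then PhNTf2, 23 °C
Reagents that add atoms: N-phenylbis(trifluoromethanesulfonimide), O=S(=O)(N(c1ccccc1)S(=O)(=O)C(F)(F)F)C(F)(F)F
Why: E1cB cleavage of the N–H carbamate (the isocyanate is trapped by diethylamine) and O-triflation of the phenoxide in the same flask; the aryl–silicon bond should survive because no fluoride is present.

Step 10
Reactants: 11 ethyl (2R,3S,4R)-3-(3,5-dimethoxyphenyl)-5,7-dimethoxy-4-(4-methoxyphenyl)-1-oxo-1,2,3,4-tetrahydronaphthalene-2-carboxylate; 19 3,5-dimethoxy-2-(trimethylsilyl)phenyl trifluoromethanesulfonate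
Product: 21 ethyl (10R,11S,12R)-11-(3,5-dimethoxyphenyl)-2,4,7,9-tetramethoxy-10-(4-methoxyphenyl)-5-oxo-5,10,11,12-tetrahydrodibenzo[a,d]cyclooctene-12-carboxylate, via 3,5-dimethoxybenzyne 20 (not isolated)
Conditions: 19 (1.25 equiv), CsF (2.5 equiv), MeCN, 80 °C
Reagents that add atoms: none
Why: Fluoride removes the silyl group and triflate leaves to give aryne 20; the caesium enolate of 11 adds through C2 to the aryne carbon remote from the flanking methoxy group, the resulting aryl anion (ortho to that methoxy group) attacks the C1 ketone in a 4-exo-trig addition to give a benzocyclobutenoxide, and this fragments with cleavage of the old C1–C2 bond to an ester-stabilised benzylic carbanion that is protonated. The closest known reaction type is the acyl-alkylation of arynes with beta-keto esters, which with cyclic substrates is a two-carbon ring expansion. The eight-membered ring is therefore not closed end to end but arises when the fused four-membered alkoxide fragments, which turns the six-membered ring into the eight-membered one and forms the indane C2–benzofuran C4 and benzofuran C3–C3a bonds. The new stereocentre (ester-bearing C12, future indane C2) is set on protonation and, as an enolisable alpha-aryl ester centre under the basic conditions, should settle trans to the neighbouring aryl-bearing C11, while C10 and C11 are not enolisable and keep their configuration. The step needs regioselective addition to the unsymmetrical aryne and C- rather than O-arylation: the inductive effect of the methoxy group next to the aryne bond directs the nucleophile to the distal carbon, which places the ketone ortho to the oxygen that becomes the furan oxygen, and the soft ester-stabilised enolate carbon is the usual site of attack.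

Step 11
Reactants: 21 ethyl (10R,11S,12R)-11-(3,5-dimethoxyphenyl)-2,4,7,9-tetramethoxy-10-(4-methoxyphenyl)-5-oxo-5,10,11,12-tetrahydrodibenzo[a,d]cyclooctene-12-carboxylate
Product: 22 diol: C5 carbinol and C12 hydroxymethyl analogue of 21 (10R,11S,12R; C5 epimers)
Conditions: LiAlH4, THF, 0 → 23 °C
Reagents that add atoms: none
Why: Hydride reduction of the ester to the primary alcohol and of the diaryl ketone to the benzhydrol in one operation; the C5 carbinol epimers need not be separated because C5 is re-oxidised in step 12, and C10–C12 are not affected.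

Step 12
Reactants: 22 diol (C5 epimers)
Product: 23 keto aldehyde: (10R,11S,12R)-11-(3,5-dimethoxyphenyl)-2,4,7,9-tetramethoxy-10-(4-methoxyphenyl)-5-oxo-5,10,11,12-tetrahydrodibenzo[a,d]cyclooctene-12-carbaldehyde
Conditions: Dess–Martin periodinane, NaHCO3, CH2Cl2, 23 °C
Reagents that add atoms: none
Why: Dess–Martin oxidation of both alcohols under buffered conditions; the alpha-aryl aldehyde centre is already in the trans arrangement expected to be the more stable one, so any equilibration should be harmless.

Step 13
Reactants: 23 keto aldehyde; 24 4-methoxyphenylmagnesium bromide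
Product: 25 keto carbinol: C12 hydroxy(4-methoxyphenyl)methyl analogue of 23 (10R,11S,12R; carbinol epimers)
Conditions: 24 (THF solution), THF, −78 °C
Reagents that add atoms: none
Why: Grignard addition chemoselective for the aldehyde, since the diaryl ketone carries three ortho substituents and should not be attacked at −78 °C; the carbinol epimers are not separated because this centre is ionised in step 14.

Step 14
Reactants: 25 keto carbinol (carbinol epimers)
Product: 26 pentacyclic ketone: indane (C1 4-methoxyphenyl, 1S,2S,3R, all-trans) fused to the dibenzocyclooctenone, bridge methine R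
Conditions: TfOH (5 mol%), HFIP/CH2Cl2, −20 → 0 °C
Reagents that add atoms: none
Why: Intramolecular Friedel–Crafts alkylation, in which the 4-methoxybenzylic cation is captured by the ortho carbon (ortho/para to both methoxy groups) of the neighbouring 3,5-dimethoxyphenyl ring to close the five-membered indane ring, and the anisyl group should take the position trans to ring D on indane C2, the least strained arrangement in the product-like transition state.

Step 15
Reactants: 26 pentacyclic ketone
Product: 27 ortho-hydroxy ketone: 26 with the ring D methoxy group ortho to the ketone cleaved to OH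
Conditions: BCl3, CH2Cl2, −78 → 0 °C
Reagents that add atoms: none
Why: Chelation-controlled Lewis-acid ether cleavage, in which only the methoxy group ortho to the ketone can form the six-membered boron chelate and be demethylated, while the other seven aryl methyl ethers should be untouched at this temperature.

Step 16
Reactants: 27 ortho-hydroxy ketone
Product: 29 ortho-hydroxybenzhydryl p-tolyl sulfone (sulfone carbon epimers), via benzhydrol 28 (not isolated)
Conditions: LiAlH4, THF, 0 °C; aq. work-up; then p-TolSO2Na, HCO2H, CH2Cl2, 23 °C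
Reagents that add atoms: sodium p-toluenesulfinate, [Na+].[O-]S(=O)c1ccc(C)cc1
Why: Hydride reduction of the ketone, then acid-mediated SN1 substitution of the ortho-hydroxybenzhydrol by sulfinate through its quinone methide/benzhydryl cation, which should give a storable quinone methide precursor whose configuration at the sulfone carbon is immaterial.

Step 17
Reactants: 30 4-methoxybenzyl chloride
Product: 31 1-(4-methoxybenzyl)tetrahydrothiophenium chloride
Conditions: tetrahydrothiophene, MeCN, 40 °C
Reagents that add atoms: tetrahydrothiophene, C1CCSC1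
Why: S-alkylation of the sulfide by the reactive benzylic chloride (nucleophilic substitution) gives the sulfonium salt.

Step 18
Reactants: 29 ortho-hydroxybenzhydryl p-tolyl sulfone; 31 1-(4-methoxybenzyl)tetrahydrothiophenium chloride
Product: 34 octa-O-methylstenophyllol B, via sulfonium ylide 32 (not isolated), via ortho-quinone methide 33 (not isolated)
Conditions: 31 (3 equiv), LiN(SiMe3)2 (3 equiv), THF, −78 °C; then 29, −78 → 0 °C
Reagents that add atoms: none
Why: Formal [4+1] annulation of an ortho-quinone methide with a sulfur ylide, in which excess ylide 32 deprotonates the phenol, sulfinate is expelled to give 33, a second ylide should add to the exocyclic carbon from the face opposite the two flanking substituents (the anisyl group on the bridge methine and the indane C1–C2 bond, both on the same face of the eight-membered ring) and so set benzofuran C3, and the phenoxide then displaces tetrahydrothiophene in an anti SN2 closure that sets C2 trans to C3.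

Step 19
Reactants: 34 octa-O-methylstenophyllol B
Product: 35 stenophyllol B
Conditions: BBr3 (excess), CH2Cl2, −78 → 23 °C; then MeOH/H2O
Reagents that add atoms: none
Why: Lewis-acid cleavage of all eight aryl methyl ethers, in which the only centre that can ionise is the benzylic C–O carbon of the dihydrobenzofuran, and inside the rigid framework it should only re-close to the trans ring.

**Compound list**

1 | 4'-methoxyacetophenone | CC(=O)c1ccc(OC)cc1 | starting material
2 | 1-bromo-3,5-dimethoxybenzene | COc1cc(Br)cc(OC)c1 | starting material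
3 | 2-(3,5-dimethoxyphenyl)-1-(4-methoxyphenyl)ethan-1-one | COc1ccc(cc1)C(=O)Cc1cc(OC)cc(OC)c1 | intermediate
4 | ethyl bromoacetate | CCOC(=O)CBr | starting material
5 | ethyl 3-(3,5-dimethoxyphenyl)-4-(4-methoxyphenyl)-4-oxobutanoate (racemic) | CCOC(=O)CC(c1cc(OC)cc(OC)c1)C(=O)c1ccc(OC)cc1 | intermediate
6 | ethyl (3S,4S)-3-(3,5-dimethoxyphenyl)-4-hydroxy-4-(4-methoxyphenyl)butanoate | CCOC(=O)C[C@@H](c1cc(OC)cc(OC)c1)[C@H](O)c1ccc(OC)cc1 | intermediate
7 | (4S,5S)-4-(3,5-dimethoxyphenyl)-5-(4-methoxyphenyl)dihydrofuran-2(3H)-one (cis) | O=C1C[C@@H](c2cc(OC)cc(OC)c2)[C@@H](c2ccc(OC)cc2)O1 | intermediate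
8 | 3,5-dimethoxyphenyllithium | [Li]c1cc(OC)cc(OC)c1 | intermediate
9 | (3S,4S)-1,3-bis(3,5-dimethoxyphenyl)-4-hydroxy-4-(4-methoxyphenyl)butan-1-one | COc1cc(cc(OC)c1)C(=O)C[C@@H](c1cc(OC)cc(OC)c1)[C@H](O)c1ccc(OC)cc1 | intermediate
10 | (3R,4R)-3-(3,5-dimethoxyphenyl)-5,7-dimethoxy-4-(4-methoxyphenyl)-3,4-dihydronaphthalen-1(2H)-one (3,4-trans) | O=C1C[C@@H](c2cc(OC)cc(OC)c2)[C@H](c2ccc(OC)cc2)c2c(OC)cc(OC)cc21 | intermediate
11 | ethyl (2R,3S,4R)-3-(3,5-dimethoxyphenyl)-5,7-dimethoxy-4-(4-methoxyphenyl)-1-oxo-1,2,3,4-tetrahydronaphthalene-2-carboxylate (trans,trans) | CCOC(=O)[C@@H]1[C@@H](c2cc(OC)cc(OC)c2)[C@H](c2ccc(OC)cc2)c2c(OC)cc(OC)cc2C1=O | intermediate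
12 | 3,5-dimethoxyphenol | COc1cc(O)cc(OC)c1 | starting material
13 | 3,5-dimethoxyphenyl isopropylcarbamate | COc1cc(OC)cc(OC(=O)NC(C)C)c1 | intermediate
14 | 3,5-dimethoxyphenyl N-(tert-butyldimethylsilyl)-N-isopropylcarbamate | COc1cc(OC)cc(OC(=O)N(C(C)C)[Si](C)(C)C(C)(C)C)c1 | intermediate
15 | 2-lithio-3,5-dimethoxyphenyl N-(tert-butyldimethylsilyl)-N-isopropylcarbamate | COc1cc(OC)c([Li])c(OC(=O)N(C(C)C)[Si](C)(C)C(C)(C)C)c1 | intermediate
16 | 3,5-dimethoxy-2-(trimethylsilyl)phenyl N-(tert-butyldimethylsilyl)-N-isopropylcarbamate | COc1cc(OC)c([Si](C)(C)C)c(OC(=O)N(C(C)C)[Si](C)(C)C(C)(C)C)c1 | intermediate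
17 | 3,5-dimethoxy-2-(trimethylsilyl)phenyl isopropylcarbamate | COc1cc(OC)c([Si](C)(C)C)c(OC(=O)NC(C)C)c1 | intermediate
18 | 3,5-dimethoxy-2-(trimethylsilyl)phenol | COc1cc(OC)c([Si](C)(C)C)c(O)c1 | intermediate
19 | 3,5-dimethoxy-2-(trimethylsilyl)phenyl trifluoromethanesulfonate | COc1cc(OC)c([Si](C)(C)C)c(OS(=O)(=O)C(F)(F)F)c1 | intermediate
20 | 3,5-dimethoxybenzyne | COC1=CC(OC)=CC#C1 | intermediate
21 | ethyl (10R,11S,12R)-11-(3,5-dimethoxyphenyl)-2,4,7,9-tetramethoxy-10-(4-methoxyphenyl)-5-oxo-5,10,11,12-tetrahydrodibenzo[a,d]cyclooctene-12-carboxylate (ketone at future benzofuran C3, ester on future indane C2) | CCOC(=O)[C@@H]1[C@@H](c2cc(OC)cc(OC)c2)[C@H](c2ccc(OC)cc2)c2c(OC)cc(OC)cc2C(=O)c2c(OC)cc(OC)cc21 | intermediate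
22 | diol: 5-hydroxy-12-(hydroxymethyl) analogue of 21 (10R,11S,12R; C5 epimers) | OC[C@@H]1[C@@H](c2cc(OC)cc(OC)c2)[C@H](c2ccc(OC)cc2)c2c(OC)cc(OC)cc2C(O)c2c(OC)cc(OC)cc21 | intermediate
23 | keto aldehyde: 5-oxo-12-carbaldehyde analogue of 21 (10R,11S,12R) | O=C[C@@H]1[C@@H](c2cc(OC)cc(OC)c2)[C@H](c2ccc(OC)cc2)c2c(OC)cc(OC)cc2C(=O)c2c(OC)cc(OC)cc21 | intermediate
24 | 4-methoxyphenylmagnesium bromide (commercial THF solution) | COc1ccc([Mg]Br)cc1 | starting material
25 | keto carbinol: 12-[hydroxy(4-methoxyphenyl)methyl] analogue of 23 (10R,11S,12R; carbinol epimers) | COc1ccc(cc1)C(O)[C@@H]1[C@@H](c2cc(OC)cc(OC)c2)[C@H](c2ccc(OC)cc2)c2c(OC)cc(OC)cc2C(=O)c2c(OC)cc(OC)cc21 | intermediate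
26 | octamethoxy pentacyclic ketone: all-trans indane (C1 4-methoxyphenyl S, C2 S, C3 R) fused to the dibenzocyclooctenone, bridge methine R, ketone at future benzofuran C3 | COc1ccc([C@H]2c3c(OC)cc(OC)cc3[C@H]3[C@H](c4ccc(OC)cc4)c4c(OC)cc(OC)cc4C(=O)c4c(OC)cc(OC)cc4[C@H]23)cc1 | intermediate
27 | ortho-hydroxy ketone: 26 with ring D OH ortho to the ketone | COc1ccc([C@H]2c3c(OC)cc(OC)cc3[C@H]3[C@H](c4ccc(OC)cc4)c4c(OC)cc(OC)cc4C(=O)c4c(O)cc(OC)cc4[C@H]23)cc1 | intermediate
28 | ortho-hydroxybenzhydrol: carbinol from 27 (carbinol epimers) | COc1ccc([C@H]2c3c(OC)cc(OC)cc3[C@H]3[C@H](c4ccc(OC)cc4)c4c(OC)cc(OC)cc4C(O)c4c(O)cc(OC)cc4[C@H]23)cc1 | intermediate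
29 | ortho-hydroxybenzhydryl p-tolyl sulfone from 28 (epimers at the sulfone carbon) | COc1ccc([C@H]2c3c(OC)cc(OC)cc3[C@H]3[C@H](c4ccc(OC)cc4)c4c(OC)cc(OC)cc4C(S(=O)(=O)c4ccc(C)cc4)c4c(O)cc(OC)cc4[C@H]23)cc1 | intermediate
30 | 4-methoxybenzyl chloride | COc1ccc(CCl)cc1 | starting material
31 | 1-(4-methoxybenzyl)tetrahydrothiophenium chloride | COc1ccc(C[S+]2CCCC2)cc1.[Cl-] | intermediate
32 | 4-methoxybenzylidene tetrahydrothiophenium ylide | COc1ccc([CH-][S+]2CCCC2)cc1 | intermediate
33 | ortho-quinone methide from 29 (exocyclic C=C at future benzofuran C3) | COc1ccc([C@H]2c3c(OC)cc(OC)cc3[C@H]3[C@H](c4ccc(OC)cc4)c4c(OC)cc(OC)cc4C=C4C(=O)C=C(OC)C=C4[C@H]23)cc1 | intermediate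
34 | octa-O-methylstenophyllol B (trans-dihydrobenzofuran, C2 R, C3 R; indane 1S,2S,3R; bridge methine R) | COc1ccc([C@H]2c3c(OC)cc(OC)cc3[C@H]3[C@H](c4ccc(OC)cc4)c4c(OC)cc(OC)cc4[C@@H]4c5c(cc(OC)cc5[C@H]23)O[C@H]4c2ccc(OC)cc2)cc1 | intermediate
35 | stenophyllol B | Oc1ccc([C@H]2c3c(O)cc(O)cc3[C@H]3[C@H](c4ccc(O)cc4)c4c(O)cc(O)cc4[C@@H]4c5c(cc(O)cc5[C@H]23)O[C@H]4c2ccc(O)cc2)cc1 | target

**Step count and risk**

Total step count: 19. Longest linear sequence: 15 steps (1–6, 10–16, 18, 19).

Steps most likely to fail:

Step 10 (aryne insertion). The enolate carbon is flanked by the aryl-bearing C3, so C-arylation may be slower than aryne self-reaction or O-arylation. The ortho-aryl anion may also be protonated by the medium before it reaches the ketone, which would stop at plain alpha-arylation. Fallback, setting out from 11 and returning at 21: 1-iodo-3,5-dimethoxybenzene is brominated (NBS, MeCN) next to iodine to give 2-bromo-1-iodo-3,5-dimethoxybenzene F1. This is oxidised (mCPBA, TsOH·H2O) in the presence of 1,3,5-trimethoxybenzene to (2-bromo-3,5-dimethoxyphenyl)(2,4,6-trimethoxyphenyl)iodonium p-toluenesulfonate F2. The potassium enolate of 11 (t-BuOK, THF) is C-arylated by this trivalent-iodine reagent, the trimethoxyphenyl group staying on iodine, to give the quaternary alpha-(2-bromoaryl) keto ester F3. Bromine–lithium exchange (n-BuLi, THF, −100 °C) then generates the same ortho-aryl anion in an aprotic medium. Its Parham-type addition to the C1 ketone and retro-aldol opening of the cyclobutenoxide give 21 after protonation.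

Step 18 ([4+1] annulation). The ylide may add to the quinone methide with poor facial selectivity. The semi-stabilised ylide may also be lost by O-benzylation of the phenoxide or by self-condensation before it adds. Fallback, setting out from 26 and returning at 35, with the benzofuran C3 centre under thermodynamic control: ylide 32 (made as in step 18) converts the ketone of 26 into the spiro-epoxide F4 (Corey–Chaykovsky epoxidation). BF3·OEt2 opens it to the tertiary diaryl cation, and a 1,2-hydride shift (Meinwald rearrangement) gives the alpha,alpha-diaryl 4-methoxyphenyl ketone F5. Its enolisable C–H centre between ring C and ring D is equilibrated with DBU to the more stable epimer. NaBH4 gives the carbinol F6. BBr3 then ionises the 4-methoxybenzylic alcohol, the neighbouring ring D methoxy oxygen closes the trans-dihydrofuran with loss of bromomethane, and the remaining ethers are cleaved to give 35.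

Step 3 (dynamic kinetic transfer hydrogenation). The two ketone epimers may be reduced at similar rates, or epimerisation may be too slow, so that the future indane C3 centre is poorly controlled. Fallback, setting out from 2 and returning at 10, with this centre set on a non-enolisable carbon: 2 is lithiated and borylated (n-BuLi; B(Oi-Pr)3; aqueous acid) to (3,5-dimethoxyphenyl)boronic acid F7. Hayashi–Miyaura addition to furan-2(5H)-one (Rh(acac)(C2H4)2, (S)-BINAP, dioxane/H2O, 100 °C; sense chosen by analogy with cyclic enones) gives (S)-4-(3,5-dimethoxyphenyl)dihydrofuran-2(3H)-one F8. Me(MeO)NH·HCl/AlMe3 opens it to the hydroxy Weinreb amide F9, and Dess–Martin oxidation gives the aldehyde F10. Addition of 24 at −78 °C and acid-promoted lactonisation give 7 together with its C5 epimer, the trans lactone F11. Step 4 applied to the mixture gives 9 and its carbinol epimer F12, and both converge on 10 in step 5 because the carbinol carbon is ionised.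

Further compounds
F1 | step 10 | 2-bromo-1-iodo-3,5-dimethoxybenzene | COc1cc(I)c(Br)c(OC)c1
F2 | step 10 | (2-bromo-3,5-dimethoxyphenyl)(2,4,6-trimethoxyphenyl)iodonium p-toluenesulfonate | COc1cc(OC)c([I+]c2cc(OC)cc(OC)c2Br)c(OC)c1.Cc1ccc(cc1)S(=O)(=O)[O-]
F3 | step 10 | ethyl (3R,4R)-2-(2-bromo-3,5-dimethoxyphenyl)-3-(3,5-dimethoxyphenyl)-5,7-dimethoxy-4-(4-methoxyphenyl)-1-oxo-1,2,3,4-tetrahydronaphthalene-2-carboxylate (C2 configuration not controlled) | CCOC(=O)C1(c2cc(OC)cc(OC)c2Br)[C@@H](c2cc(OC)cc(OC)c2)[C@H](c2ccc(OC)cc2)c2c(OC)cc(OC)cc2C1=O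
F4 | step 18 | spiro-epoxide of 26 bearing a 4-methoxyphenyl group on the new epoxide carbon (epoxide epimers) | COc1ccc([C@H]2c3c(OC)cc(OC)cc3[C@H]3[C@H](c4ccc(OC)cc4)c4c(OC)cc(OC)cc4C4(OC4c4ccc(OC)cc4)c4c(OC)cc(OC)cc4[C@H]23)cc1
F5 | step 18 | alpha,alpha-diaryl 4-methoxyphenyl ketone from F4 (methine between ring C and ring D drawn with the configuration of the target) | COc1ccc([C@H]2c3c(OC)cc(OC)cc3[C@H]3[C@H](c4ccc(OC)cc4)c4c(OC)cc(OC)cc4[C@@H](C(=O)c4ccc(OC)cc4)c4c(OC)cc(OC)cc4[C@H]23)cc1
F6 | step 18 | carbinol from F5 (carbinol epimers) | COc1ccc([C@H]2c3c(OC)cc(OC)cc3[C@H]3[C@H](c4ccc(OC)cc4)c4c(OC)cc(OC)cc4[C@@H](C(O)c4ccc(OC)cc4)c4c(OC)cc(OC)cc4[C@H]23)cc1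
F7 | step 3 | (3,5-dimethoxyphenyl)boronic acid | COc1cc(cc(OC)c1)B(O)O
F8 | step 3 | (S)-4-(3,5-dimethoxyphenyl)dihydrofuran-2(3H)-one | O=C1C[C@@H](c2cc(OC)cc(OC)c2)CO1
F9 | step 3 | (S)-3-(3,5-dimethoxyphenyl)-4-hydroxy-N-methoxy-N-methylbutanamide | CON(C)C(=O)C[C@@H](c1cc(OC)cc(OC)c1)CO
F10 | step 3 | (S)-3-(3,5-dimethoxyphenyl)-N-methoxy-N-methyl-4-oxobutanamide | CON(C)C(=O)C[C@@H](c1cc(OC)cc(OC)c1)C=O
F11 | step 3 | (4S,5R)-4-(3,5-dimethoxyphenyl)-5-(4-methoxyphenyl)dihydrofuran-2(3H)-one (trans) | O=C1C[C@@H](c2cc(OC)cc(OC)c2)[C@H](c2ccc(OC)cc2)O1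
F12 | step 3 | (3S,4R)-1,3-bis(3,5-dimethoxyphenyl)-4-hydroxy-4-(4-methoxyphenyl)butan-1-one | COc1cc(cc(OC)c1)C(=O)C[C@@H](c1cc(OC)cc(OC)c1)[C@@H](O)c1ccc(OC)cc1
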